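**Strategy.** The route rests on disconnecting the C4–C5 bond of ring A. The cis 3β-oxygen/4β-formyl pair on quaternary C4 (O3–C3–C4(CH3)–C19HO) is read as the result of a 1,2-shift, so C19 is first built as a ring carbon between C4 and C5 of a seven-membered ring A. Lewis-acid opening of the 3β,4β-epoxide at tertiary C4 with migration of C5 from C19 to C4 closes six-membered ring A, sets C4 and releases C19 as the aldehyde in one operation. Its precursor is the trans-fused A-homo epoxide bearing a 19α-silyl ether, the 8(17)-methylene and the protected C9 side chain, so only protecting-group changes follow.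

Key step: step 16

Remarks before the steps
- Numbering: labdane numbering is used for all ring compounds (C17 = exocyclic methylene carbon, C18 = 4α-methyl, C19 = formyl carbon, C20 = 10β-methyl). In the A-homo compounds 19, 20 and 22–24, ring A is seven-membered (C1, C2, C3, C4, C19, C5, C10).
- Design: ring B and the side chain are finished before the rearrangement, because olefination and hydride reagents used afterwards would attack the C19 aldehyde. The two silyl ethers that leave the key step (TES on O3, TBDPS on O15) are orthogonal.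
- Assumption: the (S)-prolinol-derived oxazaborolidinium catalyst is taken to give the (1R,2S) adduct 4. Should the sense of induction on this diene prove opposite, the antipodal catalyst is used.

**Step 1**
Reactants: 1 (E)-pent-3-en-2-one
Product: 2 (E)-2-(triisopropylsilyloxy)penta-1,3-diene
Conditions: TIPSOTf, Et3N, Et2O, 0 °C to rt
Reagents that add atoms: triisopropylsilyl trifluoromethanesulfonate, CC(C)[Si](C(C)C)(C(C)C)OS(=O)(=O)C(F)(F)F
Why: Silyl enol ether formation by soft enolisation removes an α′-methyl proton of the O-silylated enone and should give the cross-conjugated 2-silyloxy diene with the E alkene unchanged.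

**Step 2**
Reactants: 2 (E)-2-(triisopropylsilyloxy)penta-1,3-diene; 3 2,2,2-trifluoroethyl acrylate
Product: 4 2,2,2-trifluoroethyl (1R,2S)-2-methyl-4-(triisopropylsilyloxy)cyclohex-3-ene-1-carboxylate
Conditions: protonated B-o-tolyl oxazaborolidine from (S)-α,α-diphenylprolinol (Tf2NH salt, 20 mol %), CH2Cl2, −78 to −20 °C
Reagents that add atoms: none
Why: Catalytic enantioselective Diels–Alder reaction in which the unsubstituted diene terminus (para to the silyloxy group) bonds to the acrylate β-carbon, the endo transition state places ester and methyl cis, and the chiral Lewis acid selects one acrylate face to set ring C1 (C5 of the target).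

**Step 3**
Reactants: 4 2,2,2-trifluoroethyl (1R,2S)-2-methyl-4-(triisopropylsilyloxy)cyclohex-3-ene-1-carboxylate
Product: 5 [(1R,2R)-2-methyl-4-(triisopropylsilyloxy)cyclohex-3-en-1-yl]methanol
Conditions: LiAlH4, Et2O, 0 °C
Reagents that add atoms: none
Why: Hydride reduction of the activated ester to the primary alcohol, which leaves the silyl enol ether and both stereocentres untouched.

**Step 4**
Reactants: 5 [(1R,2R)-2-methyl-4-(triisopropylsilyloxy)cyclohex-3-en-1-yl]methanol
Product: 6 (1R,2S)-2-methyl-4-(triisopropylsilyloxy)cyclohex-3-ene-1-carbaldehyde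
Conditions: Dess–Martin periodinane, NaHCO3, CH2Cl2, 0 °C
Reagents that add atoms: none
Why: Dess–Martin oxidation under buffered, non-basic conditions should give the aldehyde without epimerising its α-carbon, and the crude product is used at once.

**Step 5**
Reactants: 6 (1R,2S)-2-methyl-4-(triisopropylsilyloxy)cyclohex-3-ene-1-carbaldehyde; 7 isopropenylmagnesium bromide
Product: 8 (1S)-2-methyl-1-[(1R,2R)-2-methyl-4-(triisopropylsilyloxy)cyclohex-3-en-1-yl]prop-2-en-1-ol
Conditions: THF, −78 °C; aq. NH4Cl
Reagents that add atoms: none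
Why: Grignard 1,2-addition under Felkin–Anh control, in which the nucleophile enters anti to the branched ring carbon C2 and past the α-hydrogen, should favour the (1S)-carbinol (C19), and the minor epimer is removed by chromatography.

**Step 6**
Reactants: 8 (1S)-2-methyl-1-[(1R,2R)-2-methyl-4-(triisopropylsilyloxy)cyclohex-3-en-1-yl]prop-2-en-1-ol
Product: 9 triethylsilyl ether of 8
Conditions: TESCl, imidazole, DMAP (cat.), CH2Cl2, 0 °C to rt
Reagents that add atoms: chlorotriethylsilane, CC[Si](CC)(CC)Cl
Why: Silylation of the secondary allylic alcohol installs the group that later shields one alkene face, migrates to O3 and can be removed in the presence of a TBDPS ether.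

**Step 7**
Reactants: 9 triethylsilyl ether of 8
Product: 10 (4R)-3-methyl-4-[(1S)-2-methyl-1-(triethylsilyloxy)prop-2-en-1-yl]cyclohex-2-en-1-one
Conditions: Pd(OAc)2 (1.1 equiv), DMSO, 45 °C
Reagents that add atoms: none
Why: Saegusa–Ito oxidation, in which the palladium enolate formed from the silyl enol ether loses its only β-hydrogen (on the methyl-bearing carbon), gives the 3-methyl enone regiospecifically and keeps the C4 stereocentre.

**Step 8**
Reactants: 10 (4R)-3-methyl-4-[(1S)-2-methyl-1-(triethylsilyloxy)prop-2-en-1-yl]cyclohex-2-en-1-one; 11 but-3-enylmagnesium bromide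
Product: 12 (3S,4R)-3-(but-3-enyl)-3-methyl-4-[(1S)-2-methyl-1-(triethylsilyloxy)prop-2-en-1-yl]-1-(trimethylsilyloxy)cyclohex-1-ene
Conditions: CuBr·SMe2 (10 mol %), TMSCl, THF/DMPU, −78 °C; Et3N, cold aq. NaHCO3
Reagents that add atoms: chlorotrimethylsilane, C[Si](C)(C)Cl
Why: Copper-catalysed, chlorosilane-accelerated conjugate addition delivers the butenyl group to the β-carbon anti to the bulky C4 arm, creating the quaternary centre (C10) with butenyl trans and methyl cis to that arm, and traps the enolate regiospecifically as the silyl enol ether.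

**Step 9**
Reactants: 12 (3S,4R)-3-(but-3-enyl)-3-methyl-4-[(1S)-2-methyl-1-(triethylsilyloxy)prop-2-en-1-yl]-1-(trimethylsilyloxy)cyclohex-1-ene; 13 3-(trimethylsilyl)but-3-en-2-one
Product: 16 (2R,3S,4R)-3-(but-3-enyl)-3-methyl-4-[(1S)-2-methyl-1-(triethylsilyloxy)prop-2-en-1-yl]-2-(3-oxobutyl)cyclohexan-1-one, via lithium enolate 14 (not isolated), via α-silyl diketone 15 (not isolated)
Conditions: MeLi, THF, 0 °C; 13, −78 °C; then K2CO3, MeOH, rt
Reagents that add atoms: none
Why: Michael addition of the regiospecifically regenerated lithium enolate to an α-silyl vinyl ketone (the silyl group stabilises the adduct anion and suppresses polymerisation) is followed by methanolytic C–Si cleavage, and the same basic methanol should bring the new α-stereocentre (C9) toward the equatorial chain trans to butenyl.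

**Step 10**
Reactants: 16 (2R,3S,4R)-3-(but-3-enyl)-3-methyl-4-[(1S)-2-methyl-1-(triethylsilyloxy)prop-2-en-1-yl]-2-(3-oxobutyl)cyclohexan-1-one; 17 triethyl phosphonoacetate
Product: 18 ethyl (2E)-5-[(1R,2S,3R)-2-(but-3-enyl)-2-methyl-3-[(1S)-2-methyl-1-(triethylsilyloxy)prop-2-en-1-yl]-6-oxocyclohexyl]-3-methylpent-2-enoate
Conditions: NaH, THF, 0 °C to rt
Reagents that add atoms: none
Why: Horner–Wadsworth–Emmons olefination is expected to take the unhindered methyl ketone in preference to the doubly branched ring ketone and to give mainly the E enoate (chain trans to ester), the Z isomer being removed by chromatography.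

**Step 11**
Reactants: 18 ethyl (2E)-5-[(1R,2S,3R)-2-(but-3-enyl)-2-methyl-3-[(1S)-2-methyl-1-(triethylsilyloxy)prop-2-en-1-yl]-6-oxocyclohexyl]-3-methylpent-2-enoate
Product: 19 A-homo alkene: ethyl (13E) ester with ring A = C1–C2–C3=C4(CH3)–C19H(OSiEt3)–C5–C10, 8-oxo, 19α-OTES, 5α-H, 10β-CH3, 9β side chain
Conditions: second-generation Grubbs catalyst (5 mol %), CH2Cl2 (5 mM), 40 °C; then NaOEt (0.2 equiv), EtOH, rt
Reagents that add atoms: none
Why: Ring-closing metathesis between the butenyl and isopropenyl alkenes closes the seven-membered ring as a trisubstituted cycloalkene with a trans ring fusion (both arms equatorial), and the brief ethoxide treatment funnels any C9 epimer to the equatorial 9β chain of the now rigid bicycle.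

**Step 12**
Reactants: 19 A-homo alkene
Product: 20 A-homo 3β,4β-epoxide of 19 (epoxide trans to the 19α-OTES group)
Conditions: mCPBA, NaHCO3, CH2Cl2, 0 °C
Reagents that add atoms: 3-chloroperbenzoic acid, OOC(=O)c1cccc(Cl)c1
Why: Prilezhaev epoxidation of the only electron-rich alkene (the enoate is inert) should occur on the convex β-face, anti to the pseudo-equatorial 19α-silyloxy group that leans over the α-face, which sets C3 and the epoxide carbon C4.

**Step 13**
Reactants: 20 A-homo 3β,4β-epoxide; 21 methyltriphenylphosphonium bromide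
Product: 22 ethyl (13E)-3β,4β-epoxy-19α-(triethylsilyloxy)-A-homolabda-8(17),13-dien-15-oate
Conditions: 21, KHMDS, THF, 0 °C; then 20, 0 °C to rt
Reagents that add atoms: none
Why: Wittig methylenation with the salt-free ylide converts the hindered C8 ketone into the 8(17)-methylene, the epoxide, silyl ether and enoate being inert to the unstabilised ylide, and C9 is no longer epimerisable afterwards.

**Step 14**
Reactants: 22 ethyl (13E)-3β,4β-epoxy-19α-(triethylsilyloxy)-A-homolabda-8(17),13-dien-15-oate
Product: 23 (13E)-3β,4β-epoxy-19α-(triethylsilyloxy)-A-homolabda-8(17),13-dien-15-ol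
Conditions: DIBAL-H (2.5 equiv), CH2Cl2, −78 °C; Rochelle salt
Reagents that add atoms: none
Why: 1,2-Reduction of the α,β-unsaturated ester gives the E allylic alcohol, and at −78 °C the hindered trisubstituted epoxide and the silyl ether should not be attacked.

**Step 15**
Reactants: 23 (13E)-3β,4β-epoxy-19α-(triethylsilyloxy)-A-homolabda-8(17),13-dien-15-ol
Product: 24 (13E)-15-(tert-butyldiphenylsilyloxy)-3β,4β-epoxy-19α-(triethylsilyloxy)-A-homolabda-8(17),13-diene
Conditions: TBDPSCl, imidazole, CH2Cl2, 0 °C to rt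
Reagents that add atoms: tert-butyl(chloro)diphenylsilane, CC(C)(C)[Si](Cl)(c1ccccc1)c1ccccc1
Why: Silylation of the primary allylic alcohol gives an ether that is robust to the Lewis acid and to mild acid but fluoride-labile, hence orthogonal to the TES group and to the later acetate.

**Step 16**
Reactants: 24 (13E)-15-(tert-butyldiphenylsilyloxy)-3β,4β-epoxy-19α-(triethylsilyloxy)-A-homolabda-8(17),13-diene
Product: 25 (13E)-15-(tert-butyldiphenylsilyloxy)-3β-(triethylsilyloxy)labda-8(17),13-dien-19-al
Conditions: MABR (2 equiv, from Me3Al and 4-bromo-2,6-di-tert-butylphenol), CH2Cl2, −78 to −40 °C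
Reagents that add atoms: none
Why: Semipinacol rearrangement of a 2,3-epoxy silyl ether: the bulky aluminium phenoxide binds the epoxide oxygen on the β-face, the C4–O bond at the methyl-bearing tertiary carbon ionises, and the C19–C5 ring bond shifts to C4 on the α-face while the silyloxy lone pair turns C19 into an oxocarbenium ion, which passes its silyl group to the O3 aluminium alkoxide through a six-membered array and becomes the aldehyde (should the silyl group be lost on work-up instead, alcohol 26 results directly). The closest known reaction type is the Lewis-acid rearrangement of 2,3-epoxy alcohol silyl ethers to β-silyloxy carbonyl compounds by 1,2-shift from the carbinol carbon, which includes ring contractions of cyclic epoxy alcohols. Six-membered ring A closes by this suprafacial 1,2-alkyl shift (seven-to-six contraction, C4–C5 formed as C19–C5 breaks), not by attack of an external or tethered nucleophile. The new stereocentre C4 is controlled by the epoxide configuration: backside entry of C5 inverts C4, so the formyl carbon ends axial (β) and the methyl equatorial (α), while C3 keeps its β-oxygen and C5 migrates with retention. The step needs ring-bond migration to beat hydride shift from C19 or C3 and proton loss; the 19α-silyloxy group trans to the epoxide holds H19 syn to the breaking C4–O bond where it cannot reach the backside, the oxygen on C19 makes that carbon a better migration origin than C3, and the hindered, non-nucleophilic Lewis acid at low temperature keeps the ion pair tight.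

**Step 17**
Reactants: 25 (13E)-15-(tert-butyldiphenylsilyloxy)-3β-(triethylsilyloxy)labda-8(17),13-dien-19-al
Product: 26 (13E)-15-(tert-butyldiphenylsilyloxy)-3β-hydroxylabda-8(17),13-dien-19-al
Conditions: HF·pyridine, pyridine, THF, 0 °C
Reagents that add atoms: none
Why: Buffered acidic fluoride desilylation cleaves the secondary triethylsilyl ether much faster than the primary TBDPS ether and avoids basic conditions under which a β-hydroxy aldehyde could undergo retro-aldol cleavage.

**Step 18**
Reactants: 26 (13E)-15-(tert-butyldiphenylsilyloxy)-3β-hydroxylabda-8(17),13-dien-19-al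
Product: 27 (13E)-3β-acetoxy-15-(tert-butyldiphenylsilyloxy)labda-8(17),13-dien-19-al
Conditions: Ac2O, pyridine, DMAP (cat.), CH2Cl2, rt
Reagents that add atoms: acetic anhydride, CC(=O)OC(C)=O
Why: DMAP-catalysed acylation of the equatorial 3β-hydroxyl, the aldehyde on quaternary C4 having no α-hydrogen and being unaffected.

**Step 19**
Reactants: 27 (13E)-3β-acetoxy-15-(tert-butyldiphenylsilyloxy)labda-8(17),13-dien-19-al
Product: 28 (13E)-3β-acetoxy-15-hydroxylabda-8(17),13-dien-19-al (target)
Conditions: TBAF, AcOH, THF, 0 °C to rt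
Reagents that add atoms: none
Why: Acetic acid-buffered fluoride desilylation frees the primary allylic alcohol while the acetate and the aldehyde remain, giving the target.

**Compound list**

1 | (E)-pent-3-en-2-one | C/C=C/C(C)=O | starting material
2 | (E)-2-(triisopropylsilyloxy)penta-1,3-diene | C=C(O[Si](C(C)C)(C(C)C)C(C)C)/C=C/C | intermediate
3 | 2,2,2-trifluoroethyl acrylate | C=CC(=O)OCC(F)(F)F | starting material
4 | 2,2,2-trifluoroethyl (1R,2S)-2-methyl-4-(triisopropylsilyloxy)cyclohex-3-ene-1-carboxylate (ester cis to methyl) | CC(C)[Si](C(C)C)(C(C)C)OC1=C[C@H](C)[C@H](C(=O)OCC(F)(F)F)CC1 | intermediate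
5 | [(1R,2R)-2-methyl-4-(triisopropylsilyloxy)cyclohex-3-en-1-yl]methanol (cis) | CC(C)[Si](C(C)C)(C(C)C)OC1=C[C@H](C)[C@H](CO)CC1 | intermediate
6 | (1R,2S)-2-methyl-4-(triisopropylsilyloxy)cyclohex-3-ene-1-carbaldehyde (cis) | CC(C)[Si](C(C)C)(C(C)C)OC1=C[C@H](C)[C@H](C=O)CC1 | intermediate
7 | isopropenylmagnesium bromide | CC(=C)[Mg]Br | starting material
8 | (1S)-2-methyl-1-[(1R,2R)-2-methyl-4-(triisopropylsilyloxy)cyclohex-3-en-1-yl]prop-2-en-1-ol | CC(C)[Si](C(C)C)(C(C)C)OC1=C[C@H](C)[C@H]([C@H](O)C(C)=C)CC1 | intermediate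
9 | triethyl{[(1S)-2-methyl-1-[(1R,2R)-2-methyl-4-(triisopropylsilyloxy)cyclohex-3-en-1-yl]prop-2-en-1-yl]oxy}silane | CC(C)[Si](C(C)C)(C(C)C)OC1=C[C@H](C)[C@H]([C@H](O[Si](CC)(CC)CC)C(C)=C)CC1 | intermediate
10 | (4R)-3-methyl-4-[(1S)-2-methyl-1-(triethylsilyloxy)prop-2-en-1-yl]cyclohex-2-en-1-one | O=C1C=C(C)[C@H]([C@H](O[Si](CC)(CC)CC)C(C)=C)CC1 | intermediate
11 | but-3-enylmagnesium bromide | C=CCC[Mg]Br | starting material
12 | (3S,4R)-3-(but-3-enyl)-3-methyl-4-[(1S)-2-methyl-1-(triethylsilyloxy)prop-2-en-1-yl]-1-(trimethylsilyloxy)cyclohex-1-ene (butenyl trans to the C4 arm) | C[Si](C)(C)OC1=C[C@@](C)(CCC=C)[C@H]([C@H](O[Si](CC)(CC)CC)C(C)=C)CC1 | intermediate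
13 | 3-(trimethylsilyl)but-3-en-2-one | CC(=O)C(=C)[Si](C)(C)C | starting material
14 | lithium (3S,4R)-3-(but-3-enyl)-3-methyl-4-[(1S)-2-methyl-1-(triethylsilyloxy)prop-2-en-1-yl]cyclohex-1-en-1-olate | [Li]OC1=C[C@@](C)(CCC=C)[C@H]([C@H](O[Si](CC)(CC)CC)C(C)=C)CC1 | intermediate
15 | (3S,4R)-3-(but-3-enyl)-3-methyl-4-[(1S)-2-methyl-1-(triethylsilyloxy)prop-2-en-1-yl]-2-[3-oxo-2-(trimethylsilyl)butyl]cyclohexan-1-one (ring C2 and the silylated carbon unassigned) | O=C1CC[C@@H]([C@H](O[Si](CC)(CC)CC)C(C)=C)[C@](C)(CCC=C)C1CCC([Si](C)(C)C)C(C)=O | intermediate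
16 | (2R,3S,4R)-3-(but-3-enyl)-3-methyl-4-[(1S)-2-methyl-1-(triethylsilyloxy)prop-2-en-1-yl]-2-(3-oxobutyl)cyclohexan-1-one | O=C1CC[C@@H]([C@H](O[Si](CC)(CC)CC)C(C)=C)[C@](C)(CCC=C)[C@H]1CCC(C)=O | intermediate
17 | triethyl phosphonoacetate | CCOC(=O)CP(=O)(OCC)OCC | starting material
18 | ethyl (2E)-5-[(1R,2S,3R)-2-(but-3-enyl)-2-methyl-3-[(1S)-2-methyl-1-(triethylsilyloxy)prop-2-en-1-yl]-6-oxocyclohexyl]-3-methylpent-2-enoate | O=C1CC[C@@H]([C@H](O[Si](CC)(CC)CC)C(C)=C)[C@](C)(CCC=C)[C@H]1CC/C(C)=C/C(=O)OCC | intermediate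
19 | ethyl (13E)-8-oxo-19α-(triethylsilyloxy)-17-nor-A-homolabda-3,13-dien-15-oate; trans-fused, 5α-H, 10β-CH3, 9β side chain (5R,9R,10S,19S) | O=C1CC[C@H]2[C@H](O[Si](CC)(CC)CC)C(C)=CCC[C@]2(C)[C@H]1CC/C(C)=C/C(=O)OCC | intermediate
20 | ethyl (13E)-3β,4β-epoxy-8-oxo-19α-(triethylsilyloxy)-17-nor-A-homolabd-13-en-15-oate (3S,4S,5R,9R,10S,19S) | O=C1CC[C@H]2[C@H](O[Si](CC)(CC)CC)[C@@]3(C)O[C@H]3CC[C@]2(C)[C@H]1CC/C(C)=C/C(=O)OCC | intermediate
21 | methyltriphenylphosphonium bromide | C[P+](c1ccccc1)(c1ccccc1)c1ccccc1.[Br-] | starting material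
22 | ethyl (13E)-3β,4β-epoxy-19α-(triethylsilyloxy)-A-homolabda-8(17),13-dien-15-oate (3S,4S,5R,9S,10R,19S) | C=C1CC[C@H]2[C@H](O[Si](CC)(CC)CC)[C@@]3(C)O[C@H]3CC[C@]2(C)[C@H]1CC/C(C)=C/C(=O)OCC | intermediate
23 | (13E)-3β,4β-epoxy-19α-(triethylsilyloxy)-A-homolabda-8(17),13-dien-15-ol (3S,4S,5R,9S,10R,19S) | C=C1CC[C@H]2[C@H](O[Si](CC)(CC)CC)[C@@]3(C)O[C@H]3CC[C@]2(C)[C@H]1CC/C(C)=C/CO | intermediate
24 | (13E)-15-(tert-butyldiphenylsilyloxy)-3β,4β-epoxy-19α-(triethylsilyloxy)-A-homolabda-8(17),13-diene (3S,4S,5R,9S,10R,19S); key-step precursor | C=C1CC[C@H]2[C@H](O[Si](CC)(CC)CC)[C@@]3(C)O[C@H]3CC[C@]2(C)[C@H]1CC/C(C)=C/CO[Si](c4ccccc4)(c5ccccc5)C(C)(C)C | intermediate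
25 | (13E)-15-(tert-butyldiphenylsilyloxy)-3β-(triethylsilyloxy)labda-8(17),13-dien-19-al (3S,4R,5R,9S,10R); key-step product | C=C1CC[C@H]2[C@@](C)(C=O)[C@@H](O[Si](CC)(CC)CC)CC[C@]2(C)[C@H]1CC/C(C)=C/CO[Si](c3ccccc3)(c4ccccc4)C(C)(C)C | intermediate
26 | (13E)-15-(tert-butyldiphenylsilyloxy)-3β-hydroxylabda-8(17),13-dien-19-al | C=C1CC[C@H]2[C@@](C)(C=O)[C@@H](O)CC[C@]2(C)[C@H]1CC/C(C)=C/CO[Si](c3ccccc3)(c4ccccc4)C(C)(C)C | intermediate
27 | (13E)-3β-acetoxy-15-(tert-butyldiphenylsilyloxy)labda-8(17),13-dien-19-al | C=C1CC[C@H]2[C@@](C)(C=O)[C@@H](OC(C)=O)CC[C@]2(C)[C@H]1CC/C(C)=C/CO[Si](c3ccccc3)(c4ccccc4)C(C)(C)C | intermediate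
28 | (13E)-3β-acetoxy-15-hydroxylabda-8(17),13-dien-19-al (3S,4R,5R,9S,10R) | C=C1CC[C@H]2[C@@](C)(C=O)[C@@H](OC(C)=O)CC[C@]2(C)[C@H]1CC/C(C)=C/CO | target

**Step count and risks**

Total step count: 19. Longest linear sequence: 19 steps (1 to 28); all other building blocks are commercial.

Steps most likely to fail:

1. Step 16 (key step). After ionisation at C4, hydride transfer from C19 (to the seven-membered ketone) or from C3, or proton loss to an allylic alcohol, may outrun ring-bond migration. The reason is that in the resting chair-like form of ring A the C19–C5 bond lies nearer perpendicular than anti to the C4–O bond, so the ring must twist before C5 can bridge. Fallback: setting out from 24, the C19 triethylsilyl ether is removed selectively (HF·pyridine, pyridine, THF, 0 °C) to give the trans-epoxy alcohol F1. F1 is then rearranged as the free 2,3-epoxy alcohol with ZnBr2 in CH2Cl2 (0 °C to rt), a Lewis-acid semipinacol rearrangement of an α-hydroxy epoxide in which loss of the hydroxyl proton replaces silyl transfer. This should give hydroxy aldehyde 26 directly, where the route is rejoined (step 18).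

2. Step 12. Oxygen transfer to the C3=C4 bond may show poor facial selectivity (attack syn to the silyl ether would give the 3α,4α-epoxide), and slow Baeyer–Villiger oxidation of the C8 ketone may accompany it. Fallback: setting out from 19, should the peracid favour the α-face, NBS in aqueous THF (0 °C) is used to form the bromonium ion on that same face. Water then opens it at tertiary C4 from the other side to give the bromohydrin F2 (3α-Br, 4β-OH). K2CO3 in EtOH closes F2 by intramolecular SN2 displacement to the 3β,4β-epoxide 20, where the route is rejoined.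

3. Step 5. Felkin–Anh facial selectivity at the aldehyde may be low, and base-induced epimerisation of its α-carbon would erode the enantiomeric purity of everything downstream. Fallback: setting out from 6, the addition is run as before, and the (1R)-carbinol epimer F3 is separated and inverted instead of discarded. Mitsunobu esterification (4-nitrobenzoic acid, PPh3, DIAD, toluene, 0 °C) gives the (1S)-4-nitrobenzoate F4 with inversion, and K2CO3 in MeOH cleaves it to 8, where the route is rejoined.

**Further compounds**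

F1 | step 16 | (13E)-15-(tert-butyldiphenylsilyloxy)-3β,4β-epoxy-A-homolabda-8(17),13-dien-19α-ol | C=C1CC[C@H]2[C@H](O)[C@@]3(C)O[C@H]3CC[C@]2(C)[C@H]1CC/C(C)=C/CO[Si](c4ccccc4)(c5ccccc5)C(C)(C)C
F2 | step 12 | ethyl (13E)-3α-bromo-4β-hydroxy-8-oxo-19α-(triethylsilyloxy)-17-nor-A-homolabd-13-en-15-oate | O=C1CC[C@H]2[C@H](O[Si](CC)(CC)CC)[C@@](C)(O)[C@H](Br)CC[C@]2(C)[C@H]1CC/C(C)=C/C(=O)OCC
F3 | step 5 | (1R)-2-methyl-1-[(1R,2R)-2-methyl-4-(triisopropylsilyloxy)cyclohex-3-en-1-yl]prop-2-en-1-ol | CC(C)[Si](C(C)C)(C(C)C)OC1=C[C@H](C)[C@H]([C@@H](O)C(C)=C)CC1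
F4 | step 5 | (1S)-2-methyl-1-[(1R,2R)-2-methyl-4-(triisopropylsilyloxy)cyclohex-3-en-1-yl]prop-2-en-1-yl 4-nitrobenzoate | CC(C)[Si](C(C)C)(C(C)C)OC1=C[C@H](C)[C@H]([C@H](OC(=O)c2ccc(cc2)[N+](=O)[O-])C(C)=C)CC1
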